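**Retrosynthetic overview**
1. Feature: C2, C4, C8a and C5 are all carbonyl-derived carbons on one unbranched chain (CH3–C2–C3–C4–C4a–C8a–C8–C7–C6–C5–side chain), so a linear 2,4,6,10-tetraketone holds every carbon of the pyridone ring (N1, C2, C3, C4, C4a, C8a) and of the carbocycle (C4a, C5, C6, C7, C8, C8a).
2. Target ⇒ O-benzyl pyridine in which C5 is set by asymmetric hydrogenation of C5=C6 and the C8 hydroxyl is put in late (N-oxide rearrangement, oxidation, asymmetric transfer hydrogenation) ⇒ bicyclic 7,8-dihydroquinolin-4(1H)-one.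
3. Dihydroquinolinone ⇒ tetraketone + ammonia: N1–C2 and N1–C8a close the pyridone ring, then C4a–C5 closes the carbocycle, all in one flask.
4. Tetraketone ⇒ C4a–C8a bond by acylating the dianion of 3-methoxypentane-2,4-dione with a ketal-protected Weinreb amide; the amide comes from glutaric anhydride and (5-bromopentyl)benzene, the diketone from pentane-2,4-dione.

Key step: step 8

Assumption: the SMILES is read as the (5S,8R) isomer, in which the C5 side chain and the C8 hydroxyl are cis on the carbocycle.

**Route**

Step 1
Reactants: 1 (5-bromopentyl)benzene; 2 glutaric anhydride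
Product: 4 5-oxo-10-phenyldecanoic acid, via Grignard reagent 3 (not isolated)
Conditions: Mg, THF, 45 °C; then added slowly to 2 (1.5 equiv), THF, −78 → −20 °C; aq. HCl
Reagents that add atoms: none
Why: Acylation of a Grignard reagent by a cyclic anhydride stops at the ketone because ring opening leaves a magnesium carboxylate, and inverse addition to excess anhydride at low temperature suppresses a second addition.

Step 2
Reactants: 4 5-oxo-10-phenyldecanoic acid
Product: 6 N-methoxy-N-methyl-5-oxo-10-phenyldecanamide, via acyl imidazolide 5 (not isolated)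
Conditions: CDI (1.2 equiv), CH2Cl2, 23 °C; then MeNH(OMe)·HCl (1.5 equiv), 23 °C
Reagents that add atoms: N,O-dimethylhydroxylamine hydrochloride, CNOC.Cl
Why: Activation of the acid as its acyl imidazolide and aminolysis is a standard Weinreb amide synthesis that leaves the dialkyl ketone untouched.

Step 3
Reactants: 6 N-methoxy-N-methyl-5-oxo-10-phenyldecanamide
Product: 7 N-methoxy-N-methyl-4-[2-(5-phenylpentyl)-1,3-dioxolan-2-yl]butanamide
Conditions: HOCH2CH2OH (5 equiv), TsOH·H2O (5 mol %), PhMe, reflux, Dean–Stark
Reagents that add atoms: ethylene glycol, OCCO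
Why: Acid-catalysed ketalisation with azeotropic removal of water masks the only ketone as a 1,3-dioxolane that withstands the strongly basic acylation, while the Weinreb amide is inert to catalytic acid.

Step 4
Reactants: 8 pentane-2,4-dione
Product: 9 3-diazopentane-2,4-dione
Conditions: 4-acetamidobenzenesulfonyl azide (1.1 equiv), Et3N, MeCN, 0 → 23 °C
Reagents that add atoms: 4-acetamidobenzenesulfonyl azide, CC(=O)Nc1ccc(cc1)S(=O)(=O)N=[N+]=[N-]
Why: Regitz diazo transfer to the activated methylene of a 1,3-diketone is a standard reaction.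

Step 5
Reactants: 9 3-diazopentane-2,4-dione
Product: 10 3-methoxypentane-2,4-dione
Conditions: Rh2(OAc)4 (1 mol %), MeOH (5 equiv), CH2Cl2, 40 °C
Reagents that add atoms: methanol, CO
Why: The dirhodium carbenoid of an acceptor/acceptor diazo compound inserts into the O–H bond of methanol (carbenoid O–H insertion), which puts the methoxy group on the carbon that becomes C3.

Step 6
Reactants: 10 3-methoxypentane-2,4-dione; 7 N-methoxy-N-methyl-4-[2-(5-phenylpentyl)-1,3-dioxolan-2-yl]butanamide
Product: 12 3-methoxy-9-[2-(5-phenylpentyl)-1,3-dioxolan-2-yl]nonane-2,4,6-trione, via dilithium dianion 11 (not isolated)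
Conditions: 10 (2.5 equiv), LiN(iPr)2 (5.0 equiv), THF, −78 → 0 °C; then 7 (1.0 equiv), −78 → 0 °C; AcOH quench
Reagents that add atoms: none
Why: γ-Acylation of a β-diketone dianion at its terminal carbon by a Weinreb amide forms the C4a–C8a bond, the chelated tetrahedral adduct persisting until the quench so that the acidic triketone never meets the dianion, and the two methyl groups of 10 are equivalent so no regiochemical question arises.

Step 7
Reactants: 12 3-methoxy-9-[2-(5-phenylpentyl)-1,3-dioxolan-2-yl]nonane-2,4,6-trione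
Product: 13 3-methoxy-15-phenylpentadecane-2,4,6,10-tetraone
Conditions: 1 M aq. HCl, THF, 23 °C; crude product used at once
Reagents that add atoms: water, O
Why: Dilute aqueous acid hydrolyses the dialkyl ketal (ketal hydrolysis) while the largely enolised 1,3,5-triketone is left alone at room temperature, and 13 is carried on without storage because its active methylene can add to the freed ketone.

Step 8
Reactants: 13 3-methoxy-15-phenylpentadecane-2,4,6,10-tetraone
Product: 16 3-methoxy-2-methyl-5-(5-phenylpentyl)-7,8-dihydroquinolin-4(1H)-one, via keto pyridone 14 (not isolated), via tertiary carbinol 15 (not isolated)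
Conditions: NH4OAc (10 equiv), AcOH, 60 → 100 °C, Ar
Reagents that add atoms: ammonium acetate, CC(=O)[O-].[NH4+]
Why: Ammonia from NH4OAc condenses with a terminal carbonyl of the enolised 1,3,5-triketone (C2 or C8a) to give a vinylogous amide whose nitrogen adds to the other terminal carbonyl in a 6-exo-trig closure, and loss of water gives the aromatic 4-pyridone 14, which cannot revert. C4a, the β-carbon of the N1–C8a=C4a–C4=O vinylogous amide, then attacks the C5 ketone (protonated or as its transient iminium ion) in a 6-(enolendo)-exo-trig aldol-type closure to carbinol 15, and acid-promoted loss of water toward C6 gives the C5=C6 alkene conjugated with the pyridone. The closest known reactions are the conversion of 1,3,5-triketones into 4-pyridones by ammonia and the aldol cyclodehydration of 1,5-dicarbonyl compounds; should C4a–C5 form first, the resulting 2-acylcyclohexenone reaches 16 as well by condensation with ammonia and tautomerisation. No stereocentre is created. The step needs nitrogen to bridge C2 and C8a and not C8a and C5, and N-condensation to outrun carbon–carbon aldol aromatisation of the triketone: the enolised triketone carbonyls are far more reactive toward ammonia than the isolated C5 ketone, dihydropyridine formation is reversible whereas pyridone formation is not, the weakly acidic buffer suppresses base-mediated closure to resorcinols, and once the pyridone exists C8a is no longer an electrophile for the enolate of the C5 ketone.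

Step 9
Reactants: 16 3-methoxy-2-methyl-5-(5-phenylpentyl)-7,8-dihydroquinolin-4(1H)-one
Product: 17 4-(benzyloxy)-3-methoxy-2-methyl-5-(5-phenylpentyl)-7,8-dihydroquinoline
Conditions: BnBr (1.5 equiv), Ag2CO3 (1.0 equiv), PhMe, 80 °C, dark, Ar
Reagents that add atoms: benzyl bromide, BrCc1ccccc1
Why: Silver-mediated alkylation of a 4-pyridone takes place on oxygen (Williamson-type O-alkylation), and N-alkylation is further disfavoured here because both carbons flanking nitrogen are substituted.

Step 10
Reactants: 17 4-(benzyloxy)-3-methoxy-2-methyl-5-(5-phenylpentyl)-7,8-dihydroquinoline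
Product: 18 (5S)-4-(benzyloxy)-3-methoxy-2-methyl-5-(5-phenylpentyl)-5,6,7,8-tetrahydroquinoline
Conditions: H2 (50 bar), [Ir(cod)((S)-tBu-PHOX)][B(C6H3(CF3)2)4] (2 mol %), CH2Cl2, 23 °C
Reagents that add atoms: none
Why: Cationic iridium N,P-ligand catalysts hydrogenate unfunctionalised trisubstituted aryl alkenes of the 1-alkyl-3,4-dihydronaphthalene type enantioselectively without touching benzyl ethers or arenes (iridium-catalysed asymmetric hydrogenation), the chiral ligand choosing the alkene face and so setting C5 as S (the ligand antipode is fixed in a pilot run), and the pyridine nitrogen flanked by the C2 methyl group and C8 is too hindered to be expected to bind the metal.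

Step 11
Reactants: 18 (5S)-4-(benzyloxy)-3-methoxy-2-methyl-5-(5-phenylpentyl)-5,6,7,8-tetrahydroquinoline
Product: 19 (5S)-4-(benzyloxy)-3-methoxy-2-methyl-5-(5-phenylpentyl)-5,6,7,8-tetrahydroquinoline 1-oxide
Conditions: mCPBA (1.3 equiv), CH2Cl2, 0 → 23 °C
Reagents that add atoms: 3-chloroperbenzoic acid, OOC(=O)c1cccc(Cl)c1
Why: Peracid N-oxidation of an electron-rich pyridine is standard, and at this stage the molecule holds no alkene or other readily oxidised group.

Step 12
Reactants: 19 (5S)-4-(benzyloxy)-3-methoxy-2-methyl-5-(5-phenylpentyl)-5,6,7,8-tetrahydroquinoline 1-oxide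
Product: 21 (5S)-4-(benzyloxy)-3-methoxy-2-methyl-5-(5-phenylpentyl)-5,6,7,8-tetrahydroquinolin-8-ol (both C8 epimers), via C8 trifluoroacetate 20 (not isolated)
Conditions: (CF3CO)2O (3 equiv), CH2Cl2, 0 → 23 °C; then aq. K2CO3, MeOH, 23 °C
Reagents that add atoms: none
Why: In the Boekelheide rearrangement O-acylation of the N-oxide, deprotonation to the anhydrobase and a [3,3] shift carry the oxygen to an α-alkyl carbon, the ring methylene C8 being the expected site over the C2 methyl group because the more substituted anhydrobase is favoured, in line with simpler 2-methyl-5,6,7,8-tetrahydroquinoline N-oxides, and the C8 configuration is of no consequence since step 13 erases it.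

Step 13
Reactants: 21 (5S)-4-(benzyloxy)-3-methoxy-2-methyl-5-(5-phenylpentyl)-5,6,7,8-tetrahydroquinolin-8-ol (both C8 epimers)
Product: 22 (5S)-4-(benzyloxy)-3-methoxy-2-methyl-5-(5-phenylpentyl)-6,7-dihydroquinolin-8(5H)-one
Conditions: Dess–Martin periodinane (1.3 equiv), CH2Cl2, 23 °C
Reagents that add atoms: none
Why: Dess–Martin oxidation of a secondary pyridylic alcohol is mild, converges both C8 epimers on one ketone and cannot epimerise C5, which is not α to the new carbonyl.

Step 14
Reactants: 22 (5S)-4-(benzyloxy)-3-methoxy-2-methyl-5-(5-phenylpentyl)-6,7-dihydroquinolin-8(5H)-one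
Product: 23 (5S,8R)-4-(benzyloxy)-3-methoxy-2-methyl-5-(5-phenylpentyl)-5,6,7,8-tetrahydroquinolin-8-ol
Conditions: RuCl[(R,R)-TsDPEN](p-cymene) (2 mol %), HCO2H/Et3N (5:2), CH2Cl2, 30 °C
Reagents that add atoms: none
Why: In the Noyori–Ikariya asymmetric transfer hydrogenation of aryl and 2-pyridyl ketones the (R,R)-catalyst delivers hydride to the face that gives the 8R alcohol (pyridine ring in the role of the aryl group, as for 1-tetralone), and the substrate reinforces this because pseudoaxial attack anti to the pseudoaxial C5 chain also leads to the cis isomer.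

Step 15
Reactants: 23 (5S,8R)-4-(benzyloxy)-3-methoxy-2-methyl-5-(5-phenylpentyl)-5,6,7,8-tetrahydroquinolin-8-ol
Product: 24 (5S,8R)-8-hydroxy-3-methoxy-2-methyl-5-(5-phenylpentyl)-5,6,7,8-tetrahydroquinolin-4(1H)-one
Conditions: H2 (1 atm), Pd/C (10 wt %), EtOAc/MeOH, 23 °C
Reagents that add atoms: none
Why: Hydrogenolysis of the benzyl ether releases the 4-hydroxypyridine, which tautomerises to the 4-pyridone, while under neutral conditions the secondary C8 alcohol, the methyl ether and both stereocentres are retained.

**Compound list**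
1 | (5-bromopentyl)benzene | BrCCCCCc1ccccc1 | starting material
2 | glutaric anhydride | O=C1CCCC(=O)O1 | starting material
3 | (5-phenylpentyl)magnesium bromide (not isolated) | Br[Mg]CCCCCc1ccccc1 | intermediate
4 | 5-oxo-10-phenyldecanoic acid | OC(=O)CCCC(=O)CCCCCc1ccccc1 | intermediate
5 | 1-(1H-imidazol-1-yl)-10-phenyldecane-1,5-dione (not isolated) | O=C(CCCC(=O)CCCCCc1ccccc1)n1ccnc1 | intermediate
6 | N-methoxy-N-methyl-5-oxo-10-phenyldecanamide | CON(C)C(=O)CCCC(=O)CCCCCc1ccccc1 | intermediate
7 | N-methoxy-N-methyl-4-[2-(5-phenylpentyl)-1,3-dioxolan-2-yl]butanamide | CON(C)C(=O)CCCC1(CCCCCc2ccccc2)OCCO1 | intermediate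
8 | pentane-2,4-dione | CC(=O)CC(C)=O | starting material
9 | 3-diazopentane-2,4-dione | CC(=O)C(=[N+]=[N-])C(C)=O | intermediate
10 | 3-methoxypentane-2,4-dione | CC(=O)C(OC)C(C)=O | intermediate
11 | dilithium 3-methoxypenta-1,3-diene-2,4-diolate (not isolated) | [Li+].[Li+].C=C([O-])C(OC)=C(C)[O-] | intermediate
12 | 3-methoxy-9-[2-(5-phenylpentyl)-1,3-dioxolan-2-yl]nonane-2,4,6-trione | CC(=O)C(OC)C(=O)CC(=O)CCCC1(CCCCCc2ccccc2)OCCO1 | intermediate
13 | 3-methoxy-15-phenylpentadecane-2,4,6,10-tetraone | CC(=O)C(OC)C(=O)CC(=O)CCCC(=O)CCCCCc1ccccc1 | intermediate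
14 | 3-methoxy-2-methyl-6-(4-oxo-9-phenylnonyl)pyridin-4(1H)-one (not isolated) | COc1c(C)[nH]c(CCCC(=O)CCCCCc2ccccc2)cc1=O | intermediate
15 | 5-hydroxy-3-methoxy-2-methyl-5-(5-phenylpentyl)-5,6,7,8-tetrahydroquinolin-4(1H)-one (racemic, not isolated) | COc1c(C)[nH]c2c(c1=O)C(O)(CCCCCc1ccccc1)CCC2 | intermediate
16 | 3-methoxy-2-methyl-5-(5-phenylpentyl)-7,8-dihydroquinolin-4(1H)-one | COc1c(C)[nH]c2c(c1=O)C(CCCCCc1ccccc1)=CCC2 | intermediate
17 | 4-(benzyloxy)-3-methoxy-2-methyl-5-(5-phenylpentyl)-7,8-dihydroquinoline | COc1c(C)nc2c(c1OCc1ccccc1)C(CCCCCc1ccccc1)=CCC2 | intermediate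
18 | (5S)-4-(benzyloxy)-3-methoxy-2-methyl-5-(5-phenylpentyl)-5,6,7,8-tetrahydroquinoline | COc1c(C)nc2c(c1OCc1ccccc1)[C@@H](CCCCCc1ccccc1)CCC2 | intermediate
19 | (5S)-4-(benzyloxy)-3-methoxy-2-methyl-5-(5-phenylpentyl)-5,6,7,8-tetrahydroquinoline 1-oxide | COc1c(C)[n+]([O-])c2c(c1OCc1ccccc1)[C@@H](CCCCCc1ccccc1)CCC2 | intermediate
20 | (5S)-4-(benzyloxy)-3-methoxy-2-methyl-5-(5-phenylpentyl)-5,6,7,8-tetrahydroquinolin-8-yl trifluoroacetate (both C8 epimers, not isolated) | COc1c(C)nc2c(c1OCc1ccccc1)[C@@H](CCCCCc1ccccc1)CCC2OC(=O)C(F)(F)F | intermediate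
21 | (5S)-4-(benzyloxy)-3-methoxy-2-methyl-5-(5-phenylpentyl)-5,6,7,8-tetrahydroquinolin-8-ol (both C8 epimers) | COc1c(C)nc2c(c1OCc1ccccc1)[C@@H](CCCCCc1ccccc1)CCC2O | intermediate
22 | (5S)-4-(benzyloxy)-3-methoxy-2-methyl-5-(5-phenylpentyl)-6,7-dihydroquinolin-8(5H)-one | COc1c(C)nc2c(c1OCc1ccccc1)[C@@H](CCCCCc1ccccc1)CCC2=O | intermediate
23 | (5S,8R)-4-(benzyloxy)-3-methoxy-2-methyl-5-(5-phenylpentyl)-5,6,7,8-tetrahydroquinolin-8-ol | COc1c(C)nc2c(c1OCc1ccccc1)[C@@H](CCCCCc1ccccc1)CC[C@H]2O | intermediate
24 | (5S,8R)-8-hydroxy-3-methoxy-2-methyl-5-(5-phenylpentyl)-5,6,7,8-tetrahydroquinolin-4(1H)-one | COc1c(C)[nH]c2c(c1=O)[C@@H](CCCCCc1ccccc1)CC[C@H]2O | target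

**Step count**
Total: 15 steps. Longest linear sequence: 13 steps (steps 1–3 and 6–15); steps 4–5 make the second fragment.

**Steps most likely to fail**

Step 8. Nitrogen may bridge the 1,5-related C8a and C5 carbonyls to give dihydropyridines, or the cascade may stall at the aromatic keto pyridone because its C4a is only a modest nucleophile toward the C5 ketone. The fallback forms the carbocycle before nitrogen is brought in, so that C5 is no longer a carbonyl when ammonia arrives. It sets out from 13: piperidinium acetate in toluene with azeotropic removal of water brings about the intramolecular Knoevenagel condensation of the active methylene C4a with the C5 ketone. This gives 2-methoxy-1-[6-oxo-2-(5-phenylpentyl)cyclohex-1-en-1-yl]butane-1,3-dione F1. Ammonia in ethanol, followed by warming in acetic acid, then condenses with C2 and the ring carbonyl C8a, and tautomerisation to the aromatic pyridone returns the route at 16.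

Step 10. The basic pyridine nitrogen may deactivate the cationic iridium hydride, the benzyloxy group peri to C5 may slow alkene coordination, or the two alkene faces may be poorly distinguished. The fallback gives up catalytic face selection for a resolution. It sets out from 16: hydrogenation over palladium on carbon (Pd/C) in methanol, which spares the pyridone and phenyl rings, gives racemic 3-methoxy-2-methyl-5-(5-phenylpentyl)-5,6,7,8-tetrahydroquinolin-4(1H)-one F2. O-Benzylation with benzyl bromide and Ag2CO3 as in step 9 gives racemic 4-(benzyloxy)-3-methoxy-2-methyl-5-(5-phenylpentyl)-5,6,7,8-tetrahydroquinoline F3. Preparative chromatography on a chiral stationary phase separates the enantiomers; (5R)-4-(benzyloxy)-3-methoxy-2-methyl-5-(5-phenylpentyl)-5,6,7,8-tetrahydroquinoline F4 is set aside and the (5S)-enantiomer rejoins the route at 18.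

Step 6. Proton transfer from the α-methylene of the amide to the strongly basic dianion, or slow addition to the weakly electrophilic Weinreb amide, may return the starting materials. The fallback replaces the acylation by an aldol addition and an oxidation. It sets out from 7: iBu2AlH in THF at −78 °C reduces the Weinreb amide to 4-[2-(5-phenylpentyl)-1,3-dioxolan-2-yl]butanal F5. Dianion 11 adds through its terminal carbon to this aldehyde at −78 °C to give 6-hydroxy-3-methoxy-9-[2-(5-phenylpentyl)-1,3-dioxolan-2-yl]nonane-2,4-dione F6. Dess–Martin oxidation of the secondary alcohol returns the route at 12.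

**Further compounds**
F1 | step 8 | 2-methoxy-1-[6-oxo-2-(5-phenylpentyl)cyclohex-1-en-1-yl]butane-1,3-dione | CC(=O)C(OC)C(=O)C1=C(CCCCCc2ccccc2)CCCC1=O
F2 | step 10 | racemic 3-methoxy-2-methyl-5-(5-phenylpentyl)-5,6,7,8-tetrahydroquinolin-4(1H)-one | COc1c(C)[nH]c2c(c1=O)C(CCCCCc1ccccc1)CCC2
F3 | step 10 | racemic 4-(benzyloxy)-3-methoxy-2-methyl-5-(5-phenylpentyl)-5,6,7,8-tetrahydroquinoline | COc1c(C)nc2c(c1OCc1ccccc1)C(CCCCCc1ccccc1)CCC2
F4 | step 10 | (5R)-4-(benzyloxy)-3-methoxy-2-methyl-5-(5-phenylpentyl)-5,6,7,8-tetrahydroquinoline | COc1c(C)nc2c(c1OCc1ccccc1)[C@H](CCCCCc1ccccc1)CCC2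
F5 | step 6 | 4-[2-(5-phenylpentyl)-1,3-dioxolan-2-yl]butanal | O=CCCCC1(CCCCCc2ccccc2)OCCO1
F6 | step 6 | 6-hydroxy-3-methoxy-9-[2-(5-phenylpentyl)-1,3-dioxolan-2-yl]nonane-2,4-dione | CC(=O)C(OC)C(=O)CC(O)CCCC1(CCCCCc2ccccc2)OCCO1
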